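**Retrosynthetic overview**
- The (7R,8R)-threo target comes from hydrogenolysis of two benzyl ethers, preceded by Tamao oxidation of a cis-4-aryloxy-5-aryl-1-oxa-2-silacyclopentane (C9–Si becomes C9–OH, O7 is freed).
- That ring (O7–Si–C9–C8–C7) is the only ring formed in the route; rings A and B are bought. It comes from platinum-catalysed intramolecular hydrosilylation of the O7–SiMe2H ether of an (R)-2-aryloxy allylic alcohol (C8=C9 enol ether), which sets C8.
- The enol ether comes from Tebbe methylenation of the ring B aryl ester of an (R)-O-silyl mandelic acid: the hindered O8–C4' bond is first an ester bond, and the acyl carbon becomes C8.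
- C7 comes from asymmetric transfer hydrogenation of the ring A glyoxylate (aryl Grignard plus diethyl oxalate, after Mitsunobu etherification of 4-bromo-2,6-dimethoxyphenol); the ring B phenol comes from hydroboration of 4-allyl-2,6-dimethoxyphenol.
- Feature used: the C7 benzylic carbinol on ring A next to C8, which carries the ring B aryloxy oxygen and the C9 hydroxymethyl group. This C7(OH)–C8(OAr)–C9H2OH array is the anti-Markovnikov hydrate of a 2-aryloxy allylic alcohol, with C8 syn (threo) to C7.

Key step: step 12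

Remark (labels): C7 is the benzylic carbinol carbon, C8 the carbon bearing the ring B aryloxy group, C9 the hydroxymethyl carbon; ring A is the aryl on C7, ring B the aryloxy ring on C8; ArA = 4-{[1,3-bis(benzyloxy)propan-2-yl]oxy}-3,5-dimethoxyphenyl.

Remark (assumption): in step 3 the sense of hydride delivery is assigned from the aryl/arene CH–π model that holds for aryl ketones with this catalyst. The configuration of 7 would be confirmed before material is carried on, and the (R,R)-ligand complex would be used if the sense were opposite.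

Remark (protecting groups): the side-chain primary alcohol is carried through the key step as a second dimethylsilyl ether. This removes the need for a selective desilylation, and the group falls off in the oxidation of step 13.

**Step 1**
Reactants: 1 4-bromo-2,6-dimethoxyphenol; 2 1,3-bis(benzyloxy)propan-2-ol
Product: 3 5-bromo-2-{[1,3-bis(benzyloxy)propan-2-yl]oxy}-1,3-dimethoxybenzene (ArA–Br)
Conditions: PPh3, DIAD, THF, 0 °C to rt
Reagents that add atoms: none
Why: Mitsunobu etherification, in which the acidic phenol protonates the betaine and displaces the activated secondary carbinol by SN2; the carbinol carbon is not stereogenic, so inversion is without consequence.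

**Step 2**
Reactants: 3 ArA–Br; 4 diethyl oxalate
Product: 6 ethyl 2-ArA-2-oxoacetate, via arylmagnesium bromide 5 (not isolated)
Conditions: Mg turnings (I2 cat.), THF, reflux; then added to 4 (3 equiv), THF, −78 °C; then 1 M HCl
Reagents that add atoms: none
Why: Grignard formation followed by acyl substitution on excess diethyl oxalate at low temperature, where the tetrahedral magnesium alkoxide persists until the quench and so stops at the α-keto ester.

**Step 3**
Reactants: 6 ethyl 2-ArA-2-oxoacetate
Product: 7 ethyl (2R)-2-ArA-2-hydroxyacetate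
Conditions: RuCl[(S,S)-TsDPEN](p-cymene) (1 mol%), HCO2H/Et3N (5:2), EtOAc, rt
Reagents that add atoms: none
Why: Noyori asymmetric transfer hydrogenation of an aryl glyoxylate, in which the Ru–H/N–H pair should deliver hydrogen to the Si face of the ketone (aryl held against the p-cymene ligand) and so set C7 as R.

**Step 4**
Reactants: 7 ethyl (2R)-2-ArA-2-hydroxyacetate
Product: 8 ethyl (2R)-2-ArA-2-[(tert-butyldimethylsilyl)oxy]acetate
Conditions: TBSCl, imidazole, DMF, rt
Reagents that add atoms: tert-butyldimethylsilyl chloride, CC(C)(C)[Si](C)(C)Cl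
Why: Standard imidazole-mediated O-silylation of a secondary α-hydroxy ester, which leaves C7 untouched.

**Step 5**
Reactants: 8 ethyl (2R)-2-ArA-2-[(tert-butyldimethylsilyl)oxy]acetate
Product: 9 (2R)-2-ArA-2-[(tert-butyldimethylsilyl)oxy]acetic acid
Conditions: LiOH·H2O, THF/H2O (3:1), 0 °C to rt; then 1 M HCl to pH 3, 0 °C
Reagents that add atoms: lithium hydroxide, [Li+].[OH-]
Why: Saponification at low temperature, which the secondary TBS ether tolerates and in which the electron-rich aryl group disfavours enolisation, so C7 should keep its configuration.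

**Step 6**
Reactants: 10 4-allyl-2,6-dimethoxyphenol
Product: 12 4-(3-hydroxypropyl)-2,6-dimethoxyphenol, via bis(9-BBN) adduct 11 (not isolated)
Conditions: 9-BBN (2.3 equiv), THF, 0 °C to rt; then 3 M NaOH, 30% H2O2, 0 °C to rt
Reagents that add atoms: hydrogen peroxide, OO
Why: Anti-Markovnikov hydroboration–oxidation of the terminal alkene (one equivalent of borane is consumed by the phenol), with C–B to C–O oxidation giving the primary alcohol.

**Step 7**
Reactants: 12 4-(3-hydroxypropyl)-2,6-dimethoxyphenol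
Product: 13 4-{3-[(tert-butyldimethylsilyl)oxy]propyl}-2,6-dimethoxyphenol
Conditions: TBSCl (1.05 equiv), imidazole, CH2Cl2, 0 °C
Reagents that add atoms: tert-butyldimethylsilyl chloride, CC(C)(C)[Si](C)(C)Cl
Why: Chemoselective silylation, since the unhindered primary alcohol should react well before the di-ortho-substituted, internally hydrogen-bonded phenol.

**Step 8**
Reactants: 9 (2R)-2-ArA-2-[(tert-butyldimethylsilyl)oxy]acetic acid; 13 4-{3-[(tert-butyldimethylsilyl)oxy]propyl}-2,6-dimethoxyphenol
Product: 14 4-{3-[(tert-butyldimethylsilyl)oxy]propyl}-2,6-dimethoxyphenyl (2R)-2-ArA-2-[(tert-butyldimethylsilyl)oxy]acetate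
Conditions: DIC, DMAP (0.1 equiv), CH2Cl2, 0 °C to rt
Reagents that add atoms: none
Why: Steglich esterification, in which the acylpyridinium ion acylates the phenol; catalytic DMAP and low temperature are chosen to keep the C7–H of the activated acid from exchanging.

**Step 9**
Reactants: 14 aryl (2R)-mandelate ester
Product: 15 tert-butyl{[(1R)-1-ArA-2-(4-{3-[(tert-butyldimethylsilyl)oxy]propyl}-2,6-dimethoxyphenoxy)prop-2-en-1-yl]oxy}dimethylsilane
Conditions: Cp2Ti(μ-CH2)(μ-Cl)AlMe2 (2 equiv), pyridine, THF/toluene, −40 °C to rt; then 0.1 M NaOH, −10 °C; Et3N-deactivated silica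
Reagents that add atoms: Tebbe reagent Cp2Ti(μ-CH2)(μ-Cl)AlMe2, C[Al-]1(C)C[Ti](C2C=CC=C2)(C3C=CC=C3)[Cl+]1
Why: Tebbe methylenation, in which Cp2Ti=CH2 adds to the ester carbonyl and the oxatitanacyclobutane cycloreverts to the aryl enol ether; the reagent is not basic, so C7 is not epimerised, and aryl esters are known substrates.

**Step 10**
Reactants: 15 bis-TBS enol ether
Product: 16 (1R)-1-ArA-2-[4-(3-hydroxypropyl)-2,6-dimethoxyphenoxy]prop-2-en-1-ol
Conditions: Bu4NF (3 equiv), THF, 0 °C to rt; NaHCO3 work-up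
Reagents that add atoms: none
Why: Fluoride-induced cleavage of both silyl ethers under basic conditions, which the acid-labile aryl enol ether and the benzyl ethers should tolerate.

**Step 11**
Reactants: 16 enol ether diol
Product: 17 {[(1R)-1-ArA-2-(4-{3-[(dimethylsilyl)oxy]propyl}-2,6-dimethoxyphenoxy)prop-2-en-1-yl]oxy}dimethylsilane (O7–SiMe2H and side-chain O–SiMe2H)
Conditions: (HMe2Si)2NH (3 equiv), hexane, 25 to 50 °C; volatiles removed in vacuo, used crude
Reagents that add atoms: 1,1,3,3-tetramethyldisilazane, C[SiH](C)N[SiH](C)C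
Why: Neutral O-silylation by a disilazane with ammonia as the only by-product, which installs the tethered Si–H on O7 and at the same time masks the side-chain alcohol as a silyl ether that step 13 removes.

**Step 12**
Reactants: 17 bis(dimethylsilyl) ether of the 2-aryloxy allylic alcohol
Product: 18 (4S,5R)-5-ArA-4-(4-{3-[(dimethylsilyl)oxy]propyl}-2,6-dimethoxyphenoxy)-2,2-dimethyl-1,2-oxasilolane (aryl and aryloxy cis)
Conditions: Pt2[(CH2=CHSiMe2)2O]3 (0.5 mol% Pt), hexane (0.05 M), 25 to 60 °C, base-washed glassware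
Reagents that add atoms: none
Why: Intramolecular hydrosilylation by the Chalk–Harrod mechanism: the O7–SiMe2–H bond adds oxidatively to zerovalent platinum, the tethered C8=C9 enol ether inserts into Pt–H with hydrogen going to C8 and platinum to C9, and C9–Si reductive elimination releases the ring. The closest known reaction is the platinum-catalysed intramolecular hydrosilylation of α-hydroxy alkyl enol ethers, which after oxidation gives 2,3-syn 2-alkoxy-1,3-diols; here the enol oxygen carries an aryl group in place of an alkyl group. The one ring closed, the 1-oxa-2-silacyclopentane O7–Si–C9–C8–C7, forms in the 5-endo mode because the short O7–Si tether can bring silicon only to the terminal carbon C9, the 4-exo alternative being a strained four-membered oxasiletane. The new stereocentre C8 is controlled by C7 through 1,2-induction: in the cyclic transition state the C7–H bond lies near the enol ether plane beside the C8 aryloxy group to minimise A(1,2) strain, the ring A aryl points to the face away from platinum, and hydride reaches C8 on the tether side, which puts aryl and aryloxy cis on the ring, the arrangement that becomes threo (7R,8R) after oxidation. The step needs regioselectivity (silicon to C9), facial selectivity at C8 and chemoselectivity between the two Si–H groups; the tether length should secure the first, the allylic strain of the 1,1-disubstituted enol ether the second, and the third follows because only the O7-bound silane can reach the alkene through a five-membered ring while the side-chain silane stays a spectator at this dilution. A neutral platinum catalyst is used because the aryl enol ether would hydrolyse under acid.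

**Step 13**
Reactants: 18 oxasilolane
Product: 19 (1R,2R)-1-ArA-2-[4-(3-hydroxypropyl)-2,6-dimethoxyphenoxy]propane-1,3-diol
Conditions: KF, KHCO3, 30% H2O2, THF/MeOH (1:1), rt to 40 °C; Na2S2O3 quench
Reagents that add atoms: hydrogen peroxide, OO
Why: Tamao oxidation, in which fluoride-activated silicon takes up hydroperoxide and C9 migrates from silicon to oxygen; the same medium solvolyses the O7–Si bond and the side-chain silyl ether, and C7 and C8 are not touched.

**Step 14**
Reactants: 19 dibenzyl ether triol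
Product: 20 (1R,2R)-1-{4-[(1,3-dihydroxypropan-2-yl)oxy]-3,5-dimethoxyphenyl}-2-[4-(3-hydroxypropyl)-2,6-dimethoxyphenoxy]propane-1,3-diol (target)
Conditions: H2 (1 atm), 10% Pd/C, EtOH, rt, neutral medium
Reagents that add atoms: none
Why: Catalytic hydrogenolysis of the two primary benzyl ethers; in a neutral, acid-free medium the secondary benzylic C7–OH and the C8–O aryl ether should survive.

**Compound list**
1 | 4-bromo-2,6-dimethoxyphenol | COc1cc(Br)cc(OC)c1O | starting material
2 | 1,3-bis(benzyloxy)propan-2-ol | OC(COCc1ccccc1)COCc1ccccc1 | starting material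
3 | 5-bromo-2-{[1,3-bis(benzyloxy)propan-2-yl]oxy}-1,3-dimethoxybenzene | COc1cc(Br)cc(OC)c1OC(COCc2ccccc2)COCc3ccccc3 | intermediate
4 | diethyl oxalate | CCOC(=O)C(=O)OCC | starting material
5 | (4-{[1,3-bis(benzyloxy)propan-2-yl]oxy}-3,5-dimethoxyphenyl)magnesium bromide | COc1cc([Mg]Br)cc(OC)c1OC(COCc2ccccc2)COCc3ccccc3 | intermediate
6 | ethyl 2-(4-{[1,3-bis(benzyloxy)propan-2-yl]oxy}-3,5-dimethoxyphenyl)-2-oxoacetate | CCOC(=O)C(=O)c1cc(OC)c(OC(COCc2ccccc2)COCc3ccccc3)c(OC)c1 | intermediate
7 | ethyl (2R)-2-(4-{[1,3-bis(benzyloxy)propan-2-yl]oxy}-3,5-dimethoxyphenyl)-2-hydroxyacetate | COc1cc([C@@H](O)C(=O)OCC)cc(OC)c1OC(COCc2ccccc2)COCc3ccccc3 | intermediate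
8 | ethyl (2R)-2-(4-{[1,3-bis(benzyloxy)propan-2-yl]oxy}-3,5-dimethoxyphenyl)-2-[(tert-butyldimethylsilyl)oxy]acetate | COc1cc([C@@H](O[Si](C)(C)C(C)(C)C)C(=O)OCC)cc(OC)c1OC(COCc2ccccc2)COCc3ccccc3 | intermediate
9 | (2R)-2-(4-{[1,3-bis(benzyloxy)propan-2-yl]oxy}-3,5-dimethoxyphenyl)-2-[(tert-butyldimethylsilyl)oxy]acetic acid | COc1cc([C@@H](O[Si](C)(C)C(C)(C)C)C(=O)O)cc(OC)c1OC(COCc2ccccc2)COCc3ccccc3 | intermediate
10 | 4-allyl-2,6-dimethoxyphenol | COc1cc(CC=C)cc(OC)c1O | starting material
11 | 9-{3-[4-(9-borabicyclo[3.3.1]nonan-9-yloxy)-3,5-dimethoxyphenyl]propyl}-9-borabicyclo[3.3.1]nonane | COc1cc(CCCB2C3CCCC2CCC3)cc(OC)c1OB4C5CCCC4CCC5 | intermediate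
12 | 4-(3-hydroxypropyl)-2,6-dimethoxyphenol | COc1cc(CCCO)cc(OC)c1O | intermediate
13 | 4-{3-[(tert-butyldimethylsilyl)oxy]propyl}-2,6-dimethoxyphenol | COc1cc(CCCO[Si](C)(C)C(C)(C)C)cc(OC)c1O | intermediate
14 | 4-{3-[(tert-butyldimethylsilyl)oxy]propyl}-2,6-dimethoxyphenyl (2R)-2-(4-{[1,3-bis(benzyloxy)propan-2-yl]oxy}-3,5-dimethoxyphenyl)-2-[(tert-butyldimethylsilyl)oxy]acetate | COc1cc([C@@H](O[Si](C)(C)C(C)(C)C)C(=O)Oc2c(OC)cc(CCCO[Si](C)(C)C(C)(C)C)cc2OC)cc(OC)c1OC(COCc3ccccc3)COCc4ccccc4 | intermediate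
15 | (R)-configured C7–OTBS 2-aryloxy allyl ether (C8=C9 enol ether, side-chain OTBS) | COc1cc([C@@H](O[Si](C)(C)C(C)(C)C)C(=C)Oc2c(OC)cc(CCCO[Si](C)(C)C(C)(C)C)cc2OC)cc(OC)c1OC(COCc3ccccc3)COCc4ccccc4 | intermediate
16 | (1R)-1-(4-{[1,3-bis(benzyloxy)propan-2-yl]oxy}-3,5-dimethoxyphenyl)-2-[4-(3-hydroxypropyl)-2,6-dimethoxyphenoxy]prop-2-en-1-ol | COc1cc([C@@H](O)C(=C)Oc2c(OC)cc(CCCO)cc2OC)cc(OC)c1OC(COCc3ccccc3)COCc4ccccc4 | intermediate
17 | (R)-bis(dimethylsilyl) ether of 16 (O7–SiMe2H and side-chain O–SiMe2H) | COc1cc([C@@H](O[SiH](C)C)C(=C)Oc2c(OC)cc(CCCO[SiH](C)C)cc2OC)cc(OC)c1OC(COCc3ccccc3)COCc4ccccc4 | intermediate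
18 | (4S,5R)-cis-5-aryl-4-aryloxy-2,2-dimethyl-1,2-oxasilolane (side-chain O–SiMe2H retained) | COc1cc([C@@H](O3)[C@@H](C[Si]3(C)C)Oc2c(OC)cc(CCCO[SiH](C)C)cc2OC)cc(OC)c1OC(COCc5ccccc5)COCc6ccccc6 | intermediate
19 | (1R,2R)-1-(4-{[1,3-bis(benzyloxy)propan-2-yl]oxy}-3,5-dimethoxyphenyl)-2-[4-(3-hydroxypropyl)-2,6-dimethoxyphenoxy]propane-1,3-diol | COc1cc([C@@H](O)[C@@H](CO)Oc2c(OC)cc(CCCO)cc2OC)cc(OC)c1OC(COCc3ccccc3)COCc4ccccc4 | intermediate
20 | (1R,2R)-1-{4-[(1,3-dihydroxypropan-2-yl)oxy]-3,5-dimethoxyphenyl}-2-[4-(3-hydroxypropyl)-2,6-dimethoxyphenoxy]propane-1,3-diol | COc1cc([C@@H](O)[C@@H](CO)Oc2c(OC)cc(CCCO)cc2OC)cc(OC)c1OC(CO)CO | target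

**Step count**
Total: 14 steps. Longest linear sequence: 12 steps (steps 1–5 and 8–14, from 1 to 20); steps 6–7 are the convergent branch to phenol 13.

**Steps most likely to fail, with fallbacks**

Step 12. What may go wrong: poor facial selectivity at C8 if the aryloxy group weakens the allylic-strain bias, or loss of the enol ether through platinum-mediated isomerisation or adventitious hydrolysis before insertion. The fallback replaces the silicon tether by a catalyst-controlled hydroboration. It sets out from the bis-TBS enol ether 15. Treatment with catecholborane and RhCl(PPh3)3 in THF should add boron to C9 and hydrogen to C8 with the syn preference known for rhodium-catalysed hydroboration of 1,1-disubstituted allylic silyl ethers (the uncatalysed 9-BBN reaction is anti-selective), giving the (1R,2R)-alkyl catecholboronate F1. This is oxidised without isolation (NaOH, H2O2) to the (1R,2R)-bis-TBS primary alcohol F2. Bu4NF in THF then removes both silyl ethers and the route is rejoined at 19.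

Step 9. What may go wrong: incomplete methylenation of a carbonyl flanked by the silyloxy-benzylic centre and the di-ortho-substituted aryloxy group, cleavage of the aryl ester with loss of phenoxide, or hydrolysis of the enol ether on work-up. The fallback makes C8=C9 by β-elimination instead of carbonyl methylenation and sets C7 on a ketone. It sets out from Grignard reagent 5 (made from 3 as in step 2) and phenol 13.
- 5 with 2-chloro-N-methoxy-N-methylacetamide in THF at 0 °C should give the 2-chloro-1-ArA-ethanone F3.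
- F3 and 13 with K2CO3 and catalytic KI in acetone give the phenacyl aryl ether F4.
- Aqueous formaldehyde with K2CO3 hydroxymethylates C8 to the racemic β-hydroxy ketone F5.
- Transfer hydrogenation of F5 with RuCl[(S,S)-TsDPEN](p-cymene) and HCO2H/Et3N should give the (7R)-diol F6 as a mixture of C8 epimers; this is of no consequence because C8 becomes trigonal.
- Primary-selective iodination of F6 (I2, PPh3, imidazole, 0 °C) gives the C9 iodide F7.
- TBSOTf and 2,6-lutidine protect O7 to give the silyl ether iodide F8.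
- KOtBu in THF effects E2 elimination, for which C8–H is the only β-hydrogen, and the route is rejoined at 15.

Step 8. What may go wrong: partial racemisation at C7 by α-deprotonation of the activated acyl species, and slow acylation of the hindered, hydrogen-bonded phenol that lengthens the exposure. The fallback forms the ester bond before the stereocentre exists. It sets out from keto ester 6.
- LiOH in THF/H2O gives the 2-ArA-2-oxoacetic acid F9.
- Oxalyl chloride with catalytic DMF in CH2Cl2 converts F9 into the acid chloride F10, used directly.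
- F10 with 13, Et3N and catalytic DMAP gives the aryl α-keto ester F11.
- Transfer hydrogenation of F11 with RuCl[(S,S)-TsDPEN](p-cymene) and HCO2H/Et3N should give the aryl (2R)-hydroxy ester F12.
- TBSOTf and 2,6-lutidine at −78 °C silylate O7 and the route is rejoined at 14.

**Further compounds**
F1 | step 12 | (1R,2R)-C9 catecholboronate of the bis-TBS ether (C7–OTBS, side-chain OTBS) | COc1cc([C@@H](O[Si](C)(C)C(C)(C)C)[C@@H](CB7Oc8ccccc8O7)Oc2c(OC)cc(CCCO[Si](C)(C)C(C)(C)C)cc2OC)cc(OC)c1OC(COCc3ccccc3)COCc4ccccc4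
F2 | step 12 | (2R,3R)-3-ArA-3-[(tert-butyldimethylsilyl)oxy]-2-(4-{3-[(tert-butyldimethylsilyl)oxy]propyl}-2,6-dimethoxyphenoxy)propan-1-ol | COc1cc([C@@H](O[Si](C)(C)C(C)(C)C)[C@@H](CO)Oc2c(OC)cc(CCCO[Si](C)(C)C(C)(C)C)cc2OC)cc(OC)c1OC(COCc3ccccc3)COCc4ccccc4
F3 | step 9 | 1-(4-{[1,3-bis(benzyloxy)propan-2-yl]oxy}-3,5-dimethoxyphenyl)-2-chloroethan-1-one | COc1cc(C(=O)CCl)cc(OC)c1OC(COCc2ccccc2)COCc3ccccc3
F4 | step 9 | 1-ArA-2-(4-{3-[(tert-butyldimethylsilyl)oxy]propyl}-2,6-dimethoxyphenoxy)ethan-1-one | COc1cc(C(=O)COc2c(OC)cc(CCCO[Si](C)(C)C(C)(C)C)cc2OC)cc(OC)c1OC(COCc3ccccc3)COCc4ccccc4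
F5 | step 9 | racemic 1-ArA-2-(4-{3-[(tert-butyldimethylsilyl)oxy]propyl}-2,6-dimethoxyphenoxy)-3-hydroxypropan-1-one | COc1cc(C(=O)C(CO)Oc2c(OC)cc(CCCO[Si](C)(C)C(C)(C)C)cc2OC)cc(OC)c1OC(COCc3ccccc3)COCc4ccccc4
F6 | step 9 | (1R)-1-ArA-2-(4-{3-[(tert-butyldimethylsilyl)oxy]propyl}-2,6-dimethoxyphenoxy)propane-1,3-diol, mixture of C8 epimers | COc1cc([C@@H](O)C(CO)Oc2c(OC)cc(CCCO[Si](C)(C)C(C)(C)C)cc2OC)cc(OC)c1OC(COCc3ccccc3)COCc4ccccc4
F7 | step 9 | (1R)-1-ArA-2-(4-{3-[(tert-butyldimethylsilyl)oxy]propyl}-2,6-dimethoxyphenoxy)-3-iodopropan-1-ol, mixture of C8 epimers | COc1cc([C@@H](O)C(CI)Oc2c(OC)cc(CCCO[Si](C)(C)C(C)(C)C)cc2OC)cc(OC)c1OC(COCc3ccccc3)COCc4ccccc4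
F8 | step 9 | C7–OTBS ether of F7 | COc1cc([C@@H](O[Si](C)(C)C(C)(C)C)C(CI)Oc2c(OC)cc(CCCO[Si](C)(C)C(C)(C)C)cc2OC)cc(OC)c1OC(COCc3ccccc3)COCc4ccccc4
F9 | step 8 | 2-(4-{[1,3-bis(benzyloxy)propan-2-yl]oxy}-3,5-dimethoxyphenyl)-2-oxoacetic acid | COc1cc(C(=O)C(=O)O)cc(OC)c1OC(COCc2ccccc2)COCc3ccccc3
F10 | step 8 | 2-(4-{[1,3-bis(benzyloxy)propan-2-yl]oxy}-3,5-dimethoxyphenyl)-2-oxoacetyl chloride | COc1cc(C(=O)C(=O)Cl)cc(OC)c1OC(COCc2ccccc2)COCc3ccccc3
F11 | step 8 | 4-{3-[(tert-butyldimethylsilyl)oxy]propyl}-2,6-dimethoxyphenyl 2-ArA-2-oxoacetate | COc1cc(C(=O)C(=O)Oc2c(OC)cc(CCCO[Si](C)(C)C(C)(C)C)cc2OC)cc(OC)c1OC(COCc3ccccc3)COCc4ccccc4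
F12 | step 8 | 4-{3-[(tert-butyldimethylsilyl)oxy]propyl}-2,6-dimethoxyphenyl (2R)-2-ArA-2-hydroxyacetate | COc1cc([C@@H](O)C(=O)Oc2c(OC)cc(CCCO[Si](C)(C)C(C)(C)C)cc2OC)cc(OC)c1OC(COCc3ccccc3)COCc4ccccc4
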